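**Plan**

- Retrosynthetic cuts: the N–O bond; the C-5 lactam carbonyl and C6=C7 (thiolactam, Raney Ni); the side-chain lactone at C3–C18 and C18–O (thioester plus zinc homoenolate, ketone reduction); the fused lactone at O–C11 and C12–C13 together (vinyl sulfoxide plus chloro(methyl)ketene); C10–ethyl and C11–S (conjugate addition and sulfinylation of a transposed enone); ring B at C6=C7 (ring-closing metathesis) and C9–C8 (allylation); the hydroindolenone from L-tyrosine.
- Forward order: rings C and A in one step from N-Boc-L-tyrosine, ring B by allylation and metathesis, enone transposition, ethyl and sulfinyl groups, ring D in the key step, ring E, lactam to amine, N-oxide.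
- Enabling feature: lactone ring D (O–C11–C12–C13–C14) is cis-fused to ring A, so its oxygen and C-13 sit on the adjacent carbons C-11 and C-12 on one face. With sulfur on C-11 of a C11=C12 double bond, the sulfinyl oxygen hands the O–C14–C13 unit of a ketene to C-12 by a [3,3] shift, and the thionium carbon C-11 then takes the oxygen.
- Stereochemistry: C-3 from L-tyrosine; C-9a by aza-Michael addition; C-1 by palladium hydride inversion; C-9 and C-10 by axial attack; C-12 and C-11 from the sulfur center (menthyl sulfinate); C-13 by hydrogen-atom transfer on the convex face (H-11, H-12, H-13 all cis, as the SMILES shows); C-18 by Felkin–Anh reduction; C-20 from the bromo ester; N by the ring fusion.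

Key step: step 13

Numbering remark: compounds 3–8 carry hydroindole numbering. Tricyclic compounds carry the target's numbering: ring A = C-1, C-9a, C-9, C-10, C-11, C-12; ring B = N-4, C-5 to C-9, C-9a; ring C = C-1, C-2, C-3, N-4, C-9a; ring D = fused lactone, C-13, C-14; ring E = side-chain lactone, C-18 to C-21. In all of them H-9a is trans to H-1 and cis to H-9, and H-3 is cis to H-1.

Assumption: in the ketene–sulfoxide rearrangement the enolate is delivered to the alkene face opposite to the ethyl group when 17 is (S) at sulfur. This fixes the sulfur configuration drawn for 14–18 and the choice of the (S)-sulfinate. If the opposite sense held, the enantiomeric commercial sulfinate would be used with no other change.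

**Route**

Step 1
Reactants: 1 N-Boc-L-tyrosine
Product: 3 methyl (2S,3aR,7aR)-1-Boc-3a-hydroxy-6-oxo-2,3,3a,6,7,7a-hexahydro-1H-indole-2-carboxylate (cis-fused), via spirolactone 2 (not isolated)
Conditions: PhI(OAc)2, MeOH, rt; then NaHCO3, 40 °C
Reagents that add atoms: methanol CO
Why: Hypervalent-iodine oxidative dearomatisation of the phenol with spirolactonisation by the carboxylate, then methanolysis of 2 and 5-exo aza-Michael addition of the carbamate nitrogen to one enone arm should give the cis-fused hydroindolenone, the L-tyrosine center (C-2) choosing the diastereotopic arm and so setting C-7a.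

Step 2
Reactants: 3 cis-fused hydroxy hydroindolenone
Product: 4 methyl (2S,3aR,7aR)-3a-benzoyloxy-1-Boc-6-oxo-2,3,3a,6,7,7a-hexahydro-1H-indole-2-carboxylate
Conditions: BzCl, DMAP (cat.), pyridine, CH2Cl2, rt
Reagents that add atoms: benzoyl chloride O=C(Cl)c1ccccc1
Why: DMAP-catalysed O-acylation makes the tertiary allylic alcohol a leaving group for palladium.

Step 3
Reactants: 4 tertiary allylic benzoate
Product: 5 methyl (2S,3aR,7aR)-1-Boc-6-oxo-2,3,3a,6,7,7a-hexahydro-1H-indole-2-carboxylate (trans-fused)
Conditions: Pd2(dba)3·CHCl3 (cat.), PBu3, HCO2H, Et3N, THF, rt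
Reagents that add atoms: none
Why: Tsuji-type palladium-catalysed allylic hydrogenolysis: zerovalent palladium ionises the benzoate from the face anti to it and the formate-derived hydride is passed from the metal to the more substituted allyl terminus, so H replaces O at C-3a with inversion and the ring fusion becomes trans.

Step 4
Reactants: 5 trans-fused hydroindolenone
Product: 6 methyl (2S,3aR,7S,7aS)-7-allyl-1-Boc-6-oxo-2,3,3a,6,7,7a-hexahydro-1H-indole-2-carboxylate (allyl cis to N)
Conditions: LiN(i-Pr)2, THF, −78 °C; allyl iodide, −78 → −40 °C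
Reagents that add atoms: allyl iodide C=CCI
Why: Kinetic α′-enolate alkylation: the electrophile enters axially, anti to the axial H-7a, which places the allyl group cis to nitrogen (sets C-7).

Step 5
Reactants: 6 allylated N-Boc enone
Product: 8 methyl (2S,3aR,7S,7aS)-1-acryloyl-7-allyl-6-oxo-2,3,3a,6,7,7a-hexahydro-1H-indole-2-carboxylate, via ammonium trifluoroacetate 7 (not isolated)
Conditions: TFA, CH2Cl2, 0 °C; evaporate; acryloyl chloride, i-Pr2NEt, CH2Cl2, −20 °C
Reagents that add atoms: acryloyl chloride C=CC(=O)Cl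
Why: Acidolysis of the Boc group and immediate Schotten–Baumann-type N-acylation of the ammonium salt, which is kept cold so that the β-amino ketone does not undergo retro-Michael opening.

Step 6
Reactants: 8 N-acryloyl C-allyl diene
Product: 9 tricyclic enone lactam (methyl ester on C-3; C-5 lactam with C6=C7; C-10 ketone conjugated with C11=C12)
Conditions: second-generation Grubbs catalyst RuCl2(=CHPh)(PCy3)(H2IMes) (5 mol%), CH2Cl2 (5 mM), 40 °C
Reagents that add atoms: none
Why: Ring-closing metathesis joins the acrylamide and the cis-disposed allyl group into the seven-membered unsaturated lactam (ring B).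

Step 7
Reactants: 9 tricyclic enone lactam
Product: 10 11,12-epoxy-10-ketone (epoxide on the ring A face opposite to C-8)
Conditions: t-BuOOH, DBU, CH2Cl2, 0 °C → rt
Reagents that add atoms: tert-butyl hydroperoxide CC(C)(C)OO
Why: Weitz–Scheffer nucleophilic epoxidation attacks only the enone, the unsaturated lactam being too poor an acceptor, and the anhydrous base spares the methyl ester; the epoxide face is of no consequence.

Step 8
Reactants: 10 epoxy ketone
Product: 11 allylic alcohol (12-OH on the face opposite to C-8; C10=C11)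
Conditions: N2H4·H2O, AcOH (cat.), MeOH, 0 °C → rt
Reagents that add atoms: none
Why: Wharton transposition: the epoxy hydrazone collapses with loss of N2 to the allylic alcohol, moving the oxygen from C-10 to C-12.

Step 9
Reactants: 11 allylic alcohol
Product: 12 transposed enone (C-12 ketone conjugated with C10=C11)
Conditions: Dess–Martin periodinane, CH2Cl2, 0 °C → rt
Reagents that add atoms: none
Why: Dess–Martin oxidation gives the transposed enone under non-basic conditions, which protects the now enolisable ring-fusion center C-1.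

Step 10
Reactants: 12 transposed enone
Product: 14 10-ethyl-12-oxo-11-[(R)-p-tolylsulfinyl] tricyclic lactam ester (ethyl trans to C-8; C-11 epimers), via bromomagnesium enolate 13 (not isolated)
Conditions: EtMgBr, CuBr·SMe2 (10 mol%), THF, −78 °C; then (1R,2S,5R)-menthyl (S)-p-toluenesulfinate, −78 → 0 °C; aq. NH4Cl
Reagents that add atoms: ethylmagnesium bromide CC[Mg]Br; (1R,2S,5R)-menthyl (S)-p-toluenesulfinate CC(C)[C@@H]1CC[C@@H](C)C[C@H]1O[S@](=O)c1ccc(C)cc1
Why: Copper-catalysed conjugate addition delivers ethyl to C-10 axially and anti to the axial C-8 branch on C-9 (sets C-10), and the regiodefined magnesium enolate 13 is C-sulfinylated by the menthyl sulfinate with inversion at sulfur (Andersen-type substitution), which sets the sulfur center.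

Step 11
Reactants: 14 β-keto sulfoxide
Product: 15 12-hydroxy-11-[(R)-p-tolylsulfinyl] compound (C-11 and C-12 epimers)
Conditions: NaBH4, MeOH, 0 °C
Reagents that add atoms: none
Why: Borohydride reduction of the β-keto sulfoxide; the C-11 and C-12 configurations are irrelevant because both carbons become sp2 in the next step.

Step 12
Reactants: 15 β-hydroxy sulfoxide
Product: 17 vinyl sulfoxide (C11=C12 with (S)-p-tolylsulfinyl on C-11; same spatial arrangement at sulfur as in 14), via mesylate 16 (not isolated)
Conditions: MsCl, Et3N, CH2Cl2, 0 °C; then DBU, rt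
Reagents that add atoms: none
Why: Mesylation and base-induced β-elimination towards the acidified α-sulfinyl hydrogen (E1cB) give the conjugated vinyl sulfoxide without touching the sulfur center.

Step 13
Reactants: 17 vinyl sulfoxide
Product: 20 13-chloro-13-methyl-11-(p-tolylthio) lactone cis-fused at C11–C12 (O-11 and C-13 on the ring A face opposite to the ethyl group; C-13 epimers), via acyloxysulfonium enolate 18 (not isolated), via thionium carboxylate 19 (not isolated)
Conditions: 2-chloropropanoyl chloride (4 equiv), Et3N (4 equiv, slow addition), CH2Cl2, 0 °C → rt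
Reagents that add atoms: 2-chloropropanoyl chloride CC(Cl)C(=O)Cl
Why: Vinyl sulfoxide–haloketene lactonisation (Marino lactonisation): the sulfinyl oxygen of 17 adds to chloro(methyl)ketene to give acyloxysulfonium enolate 18, whose [3,3]-sigmatropic shift forms C12–C13 and breaks S–O, and the carboxylate of the resulting thionium ion 19 then adds to C-11 to form O–C11. The closest known reaction is the same lactonisation of 1-(arylsulfinyl)cycloalkenes with dichloro- or chloroketene, of which chloro(methyl)ketene is the alkyl homologue. Ring D closes 5-exo-trig on the C11=S+ bond and can only be cis-fused, because the carboxylate hangs from C-13 on the face where C12–C13 was made. C-12 is set by the sulfur center, which delivers the enolate to the alkene face carrying the S–O bond (the face opposite to the ethyl group for the sulfoxide drawn, under the stated assumption), and the pseudoaxial C-10 ethyl group blocks the other face; C-11 follows from the tether, and C-13 is left open here and set in step 14. The step needs the sigmatropic path to win over Pummerer chemistry and [2+2] addition: sulfur on C-11 fixes the regiochemistry, sulfur has no α-C–H for a normal Pummerer reaction, and the only other alkene is the electron-poor C6=C7 of the lactam.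

Step 14
Reactants: 20 chloro thio lactone
Product: 21 tetracyclic lactone ester (ring D complete: H-11, H-12, H-13 all cis; methyl ester on C-3; C-5 lactam with C6=C7)
Conditions: Bu3SnH (3 equiv), AIBN (cat.), PhMe, 90 °C
Reagents that add atoms: none
Why: Radical chain reduction: Bu3Sn• abstracts chlorine and cleaves the C11–S bond, the planar C-13 radical takes hydrogen on the convex lactone face anti to C-1 (13-H cis to 12-H, methyl on the concave face as in the target) and the C-11 radical takes hydrogen on the exo face, which keeps the lactone cis-fused.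

Step 15
Reactants: 21 tetracyclic lactone ester
Product: 22 C-3 carboxylic acid
Conditions: LiI, EtOAc, reflux; aq. HCl work-up
Reagents that add atoms: none
Why: Nucleophilic (SN2) demethylation of the methyl ester by iodide frees the C-3 acid under non-hydrolytic, non-basic conditions that leave lactone ring D and the C-13 and C-3 centers alone.

Step 16
Reactants: 22 C-3 carboxylic acid
Product: 23 S-ethyl thioester
Conditions: EtSH, EDC·HCl, DMAP (cat.), CH2Cl2, 0 °C → rt
Reagents that add atoms: ethanethiol CCS
Why: Carbodiimide (Steglich-type) thioesterification activates the acid for ketone synthesis.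

Step 17
Reactants: 23 S-ethyl thioester; 24 methyl (R)-3-bromo-2-methylpropanoate
Product: 26 γ-keto ester (C-3 bears C(=O)CH2CH(CH3)CO2Me; 20S), via organozinc bromide 25 (not isolated)
Conditions: 24, Zn dust, LiCl, THF, 40 °C; then 23, PdCl2(PPh3)2 (5 mol%), PhMe/THF, rt
Reagents that add atoms: none
Why: Fukuyama coupling: zerovalent palladium inserts into the thioester C–S bond and the zinc homoenolate 25 transfers its alkyl group to give the ketone, the organozinc tolerating lactone, lactam and ester and carrying the C-20 center unchanged from 24.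

Step 18
Reactants: 26 γ-keto ester
Product: 28 bis-lactone unsaturated lactam (ring E closed; 18S,20S), via lithium alkoxide 27 (not isolated)
Conditions: LiBH(s-Bu)3, THF, −78 °C; warm to rt; aq. NH4Cl
Reagents that add atoms: none
Why: Felkin–Anh reduction: the bulky hydride attacks the C-18 ketone anti to the C3–N bond to give the 18S alkoxide (O syn to N), which closes onto the methyl ester to form lactone ring E.

Step 19
Reactants: 28 bis-lactone unsaturated lactam
Product: 29 thiolactam (C5=S; C6=C7)
Conditions: Lawesson's reagent, PhMe, 80 °C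
Reagents that add atoms: Lawesson's reagent COc1ccc(cc1)P1(=S)SP(=S)(S1)c1ccc(OC)cc1
Why: Thionation with Lawesson's reagent is selective for the lactam carbonyl over the two lactone carbonyls.

Step 20
Reactants: 29 thiolactam
Product: 30 tertiary amine (the target without the N-oxide oxygen)
Conditions: Raney Ni (W-2), H2 (1 atm), EtOH/THF, rt
Reagents that add atoms: none
Why: Raney nickel hydrogenolysis converts C=S into CH2 and hydrogenates the conjugated C6=C7 bond in the same operation, leaving the lactones intact.

Step 21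
Reactants: 30 tertiary amine
Product: 31 target
Conditions: mCPBA, CH2Cl2, 0 °C; K2CO3 work-up
Reagents that add atoms: mCPBA OOC(=O)c1cccc(Cl)c1
Why: Peracid N-oxidation of the tertiary amine: oxygen adds to the nitrogen lone pair, which the ring fusion holds on the face anti to H-9a, giving the N-configuration of the target.

**Compound list**

1 | N-Boc-L-tyrosine | CC(C)(C)OC(=O)N[C@@H](Cc1ccc(O)cc1)C(=O)O | starting material
2 | spirolactone, (S)-3-(Boc-amino)-1-oxaspiro[4.5]deca-6,9-diene-2,8-dione | CC(C)(C)OC(=O)N[C@H]1CC2(C=CC(=O)C=C2)OC1=O | intermediate (not isolated)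
3 | methyl (2S,3aR,7aR)-1-Boc-3a-hydroxy-6-oxo-2,3,3a,6,7,7a-hexahydro-1H-indole-2-carboxylate (cis-fused) | COC(=O)[C@@H]1C[C@@]2(O)C=CC(=O)C[C@H]2N1C(=O)OC(C)(C)C | intermediate
4 | methyl (2S,3aR,7aR)-3a-benzoyloxy-1-Boc-6-oxo-2,3,3a,6,7,7a-hexahydro-1H-indole-2-carboxylate | COC(=O)[C@@H]1C[C@@]2(OC(=O)c3ccccc3)C=CC(=O)C[C@H]2N1C(=O)OC(C)(C)C | intermediate
5 | methyl (2S,3aR,7aR)-1-Boc-6-oxo-2,3,3a,6,7,7a-hexahydro-1H-indole-2-carboxylate (trans-fused) | COC(=O)[C@@H]1C[C@@H]2C=CC(=O)C[C@H]2N1C(=O)OC(C)(C)C | intermediate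
6 | methyl (2S,3aR,7S,7aS)-7-allyl-1-Boc-6-oxo-2,3,3a,6,7,7a-hexahydro-1H-indole-2-carboxylate | COC(=O)[C@@H]1C[C@@H]2C=CC(=O)[C@@H](CC=C)[C@H]2N1C(=O)OC(C)(C)C | intermediate
7 | ammonium trifluoroacetate of N-deprotected 6 | COC(=O)[C@@H]1C[C@@H]2C=CC(=O)[C@@H](CC=C)[C@H]2[NH2+]1.[O-]C(=O)C(F)(F)F | intermediate (not isolated)
8 | methyl (2S,3aR,7S,7aS)-1-acryloyl-7-allyl-6-oxo-2,3,3a,6,7,7a-hexahydro-1H-indole-2-carboxylate | COC(=O)[C@@H]1C[C@@H]2C=CC(=O)[C@@H](CC=C)[C@H]2N1C(=O)C=C | intermediate
9 | tricyclic enone lactam (C-3 CO2Me; C-5 lactam, C6=C7; C-10 ketone, C11=C12) | O=C1[C@H]2CC=CC(=O)N3[C@H]2[C@H](C[C@H]3C(=O)OC)C=C1 | intermediate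
10 | 11,12-epoxy-10-ketone (epoxide opposite to C-8) | O=C1[C@H]2CC=CC(=O)N3[C@H]2[C@H](C[C@H]3C(=O)OC)[C@@H]2O[C@H]12 | intermediate
11 | allylic alcohol (12-OH; C10=C11) | O[C@@H]1C=C[C@H]2CC=CC(=O)N3[C@H]2[C@@H]1C[C@H]3C(=O)OC | intermediate
12 | transposed enone (C-12 ketone; C10=C11) | O=C1C=C[C@H]2CC=CC(=O)N3[C@H]2[C@@H]1C[C@H]3C(=O)OC | intermediate
13 | bromomagnesium enolate (10-ethyl; C11=C12–OMgBr) | CC[C@@H]1[C@H]2CC=CC(=O)N3[C@H]2[C@H](C[C@H]3C(=O)OC)C(O[Mg]Br)=C1 | intermediate (not isolated)
14 | 10-ethyl-12-oxo-11-[(R)-p-tolylsulfinyl] tricyclic lactam ester (C-11 epimers) | CC[C@@H]1[C@H]2CC=CC(=O)N3[C@H]2[C@H](C[C@H]3C(=O)OC)C(=O)C1[S@@](=O)c4ccc(C)cc4 | intermediate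
15 | 10-ethyl-12-hydroxy-11-[(R)-p-tolylsulfinyl] compound (C-11, C-12 epimers) | CC[C@@H]1[C@H]2CC=CC(=O)N3[C@H]2[C@H](C[C@H]3C(=O)OC)C(O)C1[S@@](=O)c4ccc(C)cc4 | intermediate
16 | 12-mesylate of 15 | CC[C@@H]1[C@H]2CC=CC(=O)N3[C@H]2[C@H](C[C@H]3C(=O)OC)C(OS(C)(=O)=O)C1[S@@](=O)c4ccc(C)cc4 | intermediate (not isolated)
17 | vinyl sulfoxide (C11=C12; (S)-p-tolylsulfinyl on C-11; 10-ethyl trans to C-8) | CC[C@@H]1[C@H]2CC=CC(=O)N3[C@H]2[C@H](C[C@H]3C(=O)OC)C=C1[S@@](=O)c4ccc(C)cc4 | intermediate
18 | acyloxysulfonium enolate (sulfinyl O acylated by the ketene) | CC[C@@H]1[C@H]2CC=CC(=O)N3[C@H]2[C@H](C[C@H]3C(=O)OC)C=C1[S@@+](OC([O-])=C(C)Cl)c4ccc(C)cc4 | intermediate (not isolated)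
19 | thionium carboxylate (C12–C13 formed; C11=S+) | CC[C@@H]1[C@H]2CC=CC(=O)N3[C@H]2[C@H](C[C@H]3C(=O)OC)[C@@H](C(C)(Cl)C([O-])=O)C1=[S+]c4ccc(C)cc4 | intermediate (not isolated)
20 | 13-chloro-13-methyl-11-(p-tolylthio) cis-fused lactone (C-13 epimers) | CC[C@@H]1[C@H]2CC=CC(=O)N3[C@H]2[C@H](C[C@H]3C(=O)OC)[C@@H]2[C@@]1(Sc4ccc(C)cc4)OC(=O)C2(C)Cl | intermediate
21 | tetracyclic lactone ester (H-11, H-12, H-13 all cis) | CC[C@@H]1[C@H]2CC=CC(=O)N3[C@H]2[C@H](C[C@H]3C(=O)OC)[C@@H]2[C@H]1OC(=O)[C@@H]2C | intermediate
22 | C-3 carboxylic acid | CC[C@@H]1[C@H]2CC=CC(=O)N3[C@H]2[C@H](C[C@H]3C(=O)O)[C@@H]2[C@H]1OC(=O)[C@@H]2C | intermediate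
23 | S-ethyl thioester | CC[C@@H]1[C@H]2CC=CC(=O)N3[C@H]2[C@H](C[C@H]3C(=O)SCC)[C@@H]2[C@H]1OC(=O)[C@@H]2C | intermediate
24 | methyl (R)-3-bromo-2-methylpropanoate | COC(=O)[C@@H](C)CBr | starting material
25 | organozinc bromide from 24 | COC(=O)[C@@H](C)C[Zn]Br | intermediate (not isolated)
26 | γ-keto ester (C-18 ketone; 20S) | CC[C@@H]1[C@H]2CC=CC(=O)N3[C@H]2[C@H](C[C@H]3C(=O)C[C@H](C)C(=O)OC)[C@@H]2[C@H]1OC(=O)[C@@H]2C | intermediate
27 | lithium (18S)-alkoxide of the hydroxy ester | CC[C@@H]1[C@H]2CC=CC(=O)N3[C@H]2[C@H](C[C@H]3[C@@H]([O-])C[C@H](C)C(=O)OC)[C@@H]2[C@H]1OC(=O)[C@@H]2C.[Li+] | intermediate (not isolated)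
28 | bis-lactone unsaturated lactam | CC[C@@H]1[C@H]2CC=CC(=O)N3[C@H]2[C@H](C[C@H]3[C@@H]2C[C@H](C)C(=O)O2)[C@@H]2[C@H]1OC(=O)[C@@H]2C | intermediate
29 | thiolactam | CC[C@@H]1[C@H]2CC=CC(=S)N3[C@H]2[C@H](C[C@H]3[C@@H]2C[C@H](C)C(=O)O2)[C@@H]2[C@H]1OC(=O)[C@@H]2C | intermediate
30 | tertiary amine (deoxy target) | CC[C@@H]1[C@H]2CCCCN3[C@H]2[C@H](C[C@H]3[C@@H]2C[C@H](C)C(=O)O2)[C@@H]2[C@H]1OC(=O)[C@@H]2C | intermediate
31 | target | CC[C@@H]1[C@H]2CCCC[N@@+]3([O-])[C@H]2[C@H](C[C@H]3[C@@H]2C[C@H](C)C(=O)O2)[C@@H]2[C@H]1OC(=O)[C@@H]2C | target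

**Totals and risks**

Total step count: 21. Longest linear sequence: 21 steps from 1; the bromo ester 24 enters in step 17.

Steps most likely to fail:

1. Step 13. The alkyl-substituted ketene may be attacked too slowly by the sulfinyl oxygen, so that ketene oligomerisation wins, or the enolate may be delivered to the wrong alkene face. The fallback sets out from 17 and comes back at 21. 17 is treated with dichloroketene (Cl3CCOCl, Zn–Cu couple, THF, −45 → 0 °C), the partner with the closest precedent, to give the 13,13-dichloro-11-(p-tolylthio) lactone F1. Bu3SnH/AIBN then strips both chlorines and the sulfur to give the 13-unsubstituted cis-lactone F2. LiN(i-Pr)2 and MeI methylate C-13 from the convex face to give the 13-epimer of 21 F3. A second enolisation followed by kinetic protonation on the convex face (2,6-di-tert-butylphenol, −78 °C) turns C-13 over and gives 21.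

2. Step 14. Hydrogen-atom transfer to the C-13 radical may show poor facial selectivity, or the radicals may add to the C6=C7 bond. The fallback sets out from 20 and comes back at 21. Zinc dust in AcOH removes the chlorine by two-electron reduction and the zinc enolate is protonated kinetically on the convex face to give the 13-H thio lactone F4. The C11–S bond alone is then cleaved with Bu3SnH/AIBN to give 21.

3. Step 10. Proton transfer between the acidic β-keto sulfoxide and the magnesium enolate may stall the sulfinylation at partial conversion and scramble the enolate. The fallback sets out from 12 and comes back at 14. Et2CuLi with TMSCl and an acidic work-up gives the 10-ethyl-12-ketone F5, which is isolated. Kinetic deprotonation at the C-11 methylene with i-Pr2NMgBr (2 equiv) and the same menthyl sulfinate then gives 14.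

Further compounds
F1 | step 13 | 13,13-dichloro-11-(p-tolylthio) cis-fused lactone | CC[C@@H]1[C@H]2CC=CC(=O)N3[C@H]2[C@H](C[C@H]3C(=O)OC)[C@@H]2[C@@]1(Sc4ccc(C)cc4)OC(=O)C2(Cl)Cl
F2 | step 13 | 13-unsubstituted cis-fused lactone | CC[C@@H]1[C@H]2CC=CC(=O)N3[C@H]2[C@H](C[C@H]3C(=O)OC)[C@@H]2[C@H]1OC(=O)C2
F3 | step 13 | 13-epimer of 21 | CC[C@@H]1[C@H]2CC=CC(=O)N3[C@H]2[C@H](C[C@H]3C(=O)OC)[C@@H]2[C@H]1OC(=O)[C@H]2C
F4 | step 14 | 13-H 11-(p-tolylthio) lactone | CC[C@@H]1[C@H]2CC=CC(=O)N3[C@H]2[C@H](C[C@H]3C(=O)OC)[C@@H]2[C@@]1(Sc4ccc(C)cc4)OC(=O)[C@@H]2C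
F5 | step 10 | 10-ethyl-12-ketone | CC[C@@H]1[C@H]2CC=CC(=O)N3[C@H]2[C@H](C[C@H]3C(=O)OC)C(=O)C1
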